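The phthalide C3 is a benzylic carbinol carbon ortho to the C1 carboxyl on the benzene ring, so it is treated as a masked aldehyde. The route rests on a catalyst-controlled alkylation of methyl 2-formyl-4,6-dimethoxybenzoate by a primary alkylzinc that already carries the complete (2S,5R,7S)-1,6-dioxaspiro[4.4]nonane. One operation forms the C3–CH2 bond, sets the remote C3 stereocentre by the chiral titanium catalyst and, through attack of the new alkoxide on the neighbouring ester, closes the five-membered lactone ring (O2–C1). The precursors are an aldehyde-ester and a mixed alkyl(trimethylsilylmethyl)zinc made from a terminal alkene; the spiroketal comes from acetone dimethylhydrazone and two chiral epoxides.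

Key step: step 6

Remark (assumption): in a 1,6-dioxaspiro[4.4]nonane neither configuration at the spiro carbon is clearly favoured. The spiroketalisation in step 4 is therefore expected to give the wanted (5R) compound together with its C5 epimer. C5 is fixed inside step 4 by chromatographic separation, and the unwanted epimer is re-equilibrated with acid and separated again. All steps after step 4 are run free of Brønsted acid.

Step 1
Reactants: 1 2-bromo-3,5-dimethoxybenzaldehyde
Product: 2 methyl 2-formyl-4,6-dimethoxybenzoate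
Conditions: Pd(OAc)2 (3 mol%), Xantphos (6 mol%), CO (1–5 bar), Et3N (2 equiv), MeOH (5 equiv), toluene, 80 °C
Reagents that add atoms: carbon monoxide [C-]#[O+]; methanol CO
Why: Palladium-catalysed methoxycarbonylation (Heck carbonylation) of the aryl bromide: oxidative addition is helped by the ortho formyl group, CO inserts and methanol cleaves the acyl-palladium, and the basic medium with little methanol should keep the product as the open methyl ester and not as the cyclic 3-methoxyphthalide.

Step 2
Reactants: 3 rac-2-(hex-5-en-1-yl)oxirane (1,2-epoxyoct-7-ene)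
Product: 4 (S)-2-(hex-5-en-1-yl)oxirane
Conditions: (S,S)-(salen)Co(III)OAc (0.5 mol%), H2O (0.55 equiv), neat, 0 °C to rt; distillation
Reagents that add atoms: none
Why: Jacobsen hydrolytic kinetic resolution: the (S,S)-cobalt salen catalyst should hydrolyse the (R)-epoxide selectively, so the volatile (S)-epoxide, which carries the future C2 of the spiroketal, is left and distilled from the diol.

Step 3
Reactants: 5 acetone N,N-dimethylhydrazone; 6 (S)-propylene oxide
Product: 7 (5S)-5-hydroxyhexan-2-one N,N-dimethylhydrazone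
Conditions: n-BuLi (1.05 equiv), THF, −78 to 0 °C; then 6, 0 °C to rt; H2O
Reagents that add atoms: none
Why: Corey–Enders alkylation: the lithium azaenolate of the hydrazone opens the epoxide at its CH2 in an SN2 reaction, so the stereocentre of 6 is not touched and becomes the future C7 of the spiroketal.

Step 4
Reactants: 7 (5S)-5-hydroxyhexan-2-one N,N-dimethylhydrazone; 4 (S)-2-(hex-5-en-1-yl)oxirane
Product: 10 (2S,5R,7S)-2-(hex-5-en-1-yl)-7-methyl-1,6-dioxaspiro[4.4]nonane, via (2S,8S)-2,8-dihydroxytetradec-13-en-5-one N,N-dimethylhydrazone 8 (not isolated), via (2S,8S)-2,8-dihydroxytetradec-13-en-5-one 9 (not isolated)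
Conditions: n-BuLi (2.1 equiv), THF, −78 to 0 °C; then 4, 0 °C to rt; H2O; then aq. oxalic acid, Et2O, rt; preparative HPLC (silica, hexane/Et2O, refractive-index detection); the 5S fraction is re-equilibrated (CSA cat., CH2Cl2, rt) and separated again
Reagents that add atoms: none
Why: A second Corey–Enders alkylation of the alkoxide–azaenolate dianion, which should metalate at the less substituted α′-methyl group, opens 4 at its CH2 to give 8, aqueous oxalic acid then hydrolyses the hydrazone to ketone 9 (its carbonyl oxygen comes from water and is lost again) and the two γ-hydroxyl groups close the spiroketal by two 5-exo-trig additions; C2 and C7 come unchanged from the epoxides, whereas C5 has no strong thermodynamic bias, so 10 should form in comparable amount with its C5 epimer, and C5 is set by the HPLC separation, with the epimer converted into more 10 by acid-catalysed spiroketal equilibration through the ring-opened oxocarbenium ion.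

Step 5
Reactants: 10 (2S,5R,7S)-2-(hex-5-en-1-yl)-7-methyl-1,6-dioxaspiro[4.4]nonane
Product: 13 {6-[(2S,5R,7S)-7-methyl-1,6-dioxaspiro[4.4]nonan-2-yl]hexyl}[(trimethylsilyl)methyl]zinc, via diethyl{6-[(2S,5R,7S)-7-methyl-1,6-dioxaspiro[4.4]nonan-2-yl]hexyl}borane 11 (not isolated), via bis{6-[(2S,5R,7S)-7-methyl-1,6-dioxaspiro[4.4]nonan-2-yl]hexyl}zinc 12 (not isolated)
Conditions: Et2BH (1.05 equiv, from BH3·SMe2 and BEt3), Et2O, 0 °C to rt; evaporate; Et2Zn (2 equiv), 0 °C; BEt3 and excess Et2Zn removed at 0.1 mmHg; (Me3SiCH2)2Zn (0.5 equiv), Et2O, rt; used as solution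
Reagents that add atoms: diethylzinc CC[Zn]CC; bis(trimethylsilylmethyl)zinc C[Si](C)(C)C[Zn]C[Si](C)(C)C
Why: Anti-Markovnikov hydroboration of the terminal alkene with Et2BH gives 11, boron–zinc exchange with Et2Zn is driven by removal of volatile BEt3 to give 12, and comproportionation with (Me3SiCH2)2Zn gives the mixed diorganozinc 13, whose CH2SiMe3 group does not transfer, so none of the valuable alkyl group is wasted; the sequence (Knochel-type preparation of functionalised diorganozincs) is acid-free and touches no stereocentre.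

Step 6
Reactants: 13 {6-[(2S,5R,7S)-7-methyl-1,6-dioxaspiro[4.4]nonan-2-yl]hexyl}[(trimethylsilyl)methyl]zinc; 2 methyl 2-formyl-4,6-dimethoxybenzoate (1.1 equiv)
Product: 15 (3R)-5,7-dimethoxy-3-{6-[(2S,5R,7S)-7-methyl-1,6-dioxaspiro[4.4]nonan-2-yl]hexyl}-2-benzofuran-1(3H)-one, via the zinc alkoxide (O–Zn–CH2SiMe3) of methyl 2-[(1R)-1-hydroxy-7-[(2S,5R,7S)-7-methyl-1,6-dioxaspiro[4.4]nonan-2-yl]heptyl]-4,6-dimethoxybenzoate 14 (not isolated)
Conditions: (1S,2S)-N,N′-bis(trifluoromethanesulfonyl)cyclohexane-1,2-diamine (8 mol%), Ti(OiPr)4 (1.2 equiv), Et2O/toluene, −20 °C; then rt; aq. NaHCO3/Rochelle salt work-up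
Reagents that add atoms: none
Why: The chiral titanium bis(sulfonamide) complex binds the formyl oxygen of 2 and the hexyl carbon of 13 is transferred from zinc to the formyl carbon while the CH2SiMe3 group stays on zinc; the benzylic alkoxide 14 then attacks the adjacent methyl ester and expels methoxide. The closest known reaction types are the titanium bis(sulfonamide)-catalysed enantioselective addition of functionalised and mixed diorganozincs to aromatic aldehydes and the tandem alkylzinc addition–lactonisation of methyl 2-formylbenzoates to 3-alkylphthalides. The lactone ring (O2–C1 bond) closes by a 5-exo-trig acyl substitution. C3 is set by the catalyst alone: by analogy with simple benzaldehydes, where the (1R,2R)-ligand gives Si-face attack, the (1S,2S)-ligand should deliver the alkyl group to the Re face, which gives (R) at C3, and the spiroketal stereocentres seven atoms away have no influence. The step needs chemoselectivity for the aldehyde over the flanked ester and the ketal, which the low reactivity of diorganozincs towards esters and ketals provides, and transfer of the right group, which the non-transferable CH2SiMe3 ligand secures; the acid-free work-up is meant to keep C5 of the spiroketal intact.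

Compound list
1 | 2-bromo-3,5-dimethoxybenzaldehyde | COc1cc(OC)c(Br)c(C=O)c1 | starting material
2 | methyl 2-formyl-4,6-dimethoxybenzoate | COC(=O)c1c(OC)cc(OC)cc1C=O | intermediate
3 | rac-2-(hex-5-en-1-yl)oxirane (1,2-epoxyoct-7-ene) | C=CCCCCC1CO1 | starting material
4 | (S)-2-(hex-5-en-1-yl)oxirane | C=CCCCC[C@H]1CO1 | intermediate
5 | acetone N,N-dimethylhydrazone | CC(C)=NN(C)C | starting material
6 | (S)-propylene oxide | C[C@H]1CO1 | starting material
7 | (5S)-5-hydroxyhexan-2-one N,N-dimethylhydrazone | C[C@H](O)CCC(C)=NN(C)C | intermediate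
8 | (2S,8S)-2,8-dihydroxytetradec-13-en-5-one N,N-dimethylhydrazone | C[C@H](O)CCC(=NN(C)C)CC[C@@H](O)CCCCC=C | intermediate
9 | (2S,8S)-2,8-dihydroxytetradec-13-en-5-one | C[C@H](O)CCC(=O)CC[C@@H](O)CCCCC=C | intermediate
10 | (2S,5R,7S)-2-(hex-5-en-1-yl)-7-methyl-1,6-dioxaspiro[4.4]nonane | C=CCCCC[C@H]1CC[C@@]2(CC[C@H](C)O2)O1 | intermediate
11 | diethyl{6-[(2S,5R,7S)-7-methyl-1,6-dioxaspiro[4.4]nonan-2-yl]hexyl}borane | CCB(CC)CCCCCC[C@H]1CC[C@@]2(CC[C@H](C)O2)O1 | intermediate
12 | bis{6-[(2S,5R,7S)-7-methyl-1,6-dioxaspiro[4.4]nonan-2-yl]hexyl}zinc | [Zn](CCCCCC[C@H]1CC[C@@]2(CC[C@H](C)O2)O1)CCCCCC[C@H]1CC[C@@]2(CC[C@H](C)O2)O1 | intermediate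
13 | {6-[(2S,5R,7S)-7-methyl-1,6-dioxaspiro[4.4]nonan-2-yl]hexyl}[(trimethylsilyl)methyl]zinc | C[Si](C)(C)C[Zn]CCCCCC[C@H]1CC[C@@]2(CC[C@H](C)O2)O1 | intermediate
14 | zinc alkoxide (O–Zn–CH2SiMe3) of methyl 2-[(1R)-1-hydroxy-7-[(2S,5R,7S)-7-methyl-1,6-dioxaspiro[4.4]nonan-2-yl]heptyl]-4,6-dimethoxybenzoate | COC(=O)c1c(OC)cc(OC)cc1[C@@H](CCCCCC[C@H]1CC[C@@]2(CC[C@H](C)O2)O1)O[Zn]C[Si](C)(C)C | intermediate
15 | (3R)-5,7-dimethoxy-3-{6-[(2S,5R,7S)-7-methyl-1,6-dioxaspiro[4.4]nonan-2-yl]hexyl}-2-benzofuran-1(3H)-one | COc1cc(OC)c2c(c1)[C@@H](CCCCCC[C@H]1CC[C@@]3(CC[C@H](C)O3)O1)OC2=O | target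

Total step count: 6
Longest linear sequence: 4 steps (steps 2, 4, 5 and 6; the branch through step 3 is equally long)

Steps most likely to fail

Step 6. Enantiofacial control may erode because the ortho ester carbonyl can chelate titanium or zinc and open a less organised or uncatalysed addition pathway. The alkoxide may also close only slowly on the hindered, doubly ortho-substituted ester. Fallback (sets out from 1 and 13, comes back at 15): the same titanium-catalysed addition of 13 is run on bromo aldehyde 1, a plain ortho-substituted benzaldehyde without a chelating ester. It should give (1R)-1-(2-bromo-3,5-dimethoxyphenyl)-7-[(2S,5R,7S)-7-methyl-1,6-dioxaspiro[4.4]nonan-2-yl]heptan-1-ol F1. A palladium-catalysed carbonylative lactonisation (Pd(OAc)2, Xantphos, CO, Et3N, toluene, 90 °C) then inserts CO into the C–Br bond, and the free benzylic hydroxyl captures the acyl-palladium to close the lactone and give 15. Ring closure is thereby taken out of the stereo-determining step and no longer depends on attack at the hindered ester.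

Step 4. Ring closure at C5 is expected to proceed without facial selectivity, and the two C5 epimers, which carry no chromophore, may prove hard to separate. Metalation of 7 at the wrong α-carbon would add to the loss. Fallback (sets out from 4, comes back at 10): C5 is set under kinetic catalyst control instead. Epoxide 4 is opened by dilithioacetate (AcOH, 2 LDA, THF, 0 to 45 °C) to (S)-4-hydroxydec-9-enoic acid F2, which lactonises (TsOH cat., toluene) to (S)-5-(hex-5-en-1-yl)oxolan-2-one F3. KHMDS and (PhO)2P(O)Cl (THF/HMPA, −78 °C) convert the lactone into the ketene acetal phosphate (S)-5-(hex-5-en-1-yl)-4,5-dihydrofuran-2-yl diphenyl phosphate F4. In parallel, commercial (S)-but-3-en-2-ol (C[C@H](O)C=C) is silylated (TBSCl, imidazole, DMF) to (S)-tert-butyl(but-3-en-2-yloxy)dimethylsilane F5 and hydroborated with 9-BBN to 9-[(3S)-3-(tert-butyldimethylsilyloxy)butyl]-9-borabicyclo[3.3.1]nonane F6. B-alkyl Suzuki–Miyaura coupling of this borane with the phosphate (PdCl2(dppf), aq. Cs2CO3, DMF, rt) should give tert-butyl{[(2S)-4-[(5S)-5-(hex-5-en-1-yl)-4,5-dihydrofuran-2-yl]butan-2-yl]oxy}dimethylsilane F7, and TBAF (THF) then frees the hydroxy enol ether (2S)-4-[(5S)-5-(hex-5-en-1-yl)-4,5-dihydrofuran-2-yl]butan-2-ol F8. A confined chiral imidodiphosphoric acid (5 mol%, non-polar solvent, −30 °C) protonates the enol ether and steers attack of the tethered hydroxyl to one face of the oxocarbenium ion (catalytic asymmetric spiroacetalisation of a hydroxy enol ether). The catalyst antipode that leads to the 5R epimer is chosen in a test run with both, and the product is 10.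

Step 5. The small dialkylborane may attack the ketal reductively, and boron–zinc exchange may stay incomplete, so that boron species reach step 6 and open a racemic background addition. Fallback (sets out from 10, comes back at 12): boron is avoided. Hydrozirconation of 10 with Cp2Zr(H)Cl (CH2Cl2, rt) gives chlorobis(cyclopentadienyl){6-[(2S,5R,7S)-7-methyl-1,6-dioxaspiro[4.4]nonan-2-yl]hexyl}zirconium F9. Iodine (0 °C) cleaves it to (2S,5R,7S)-2-(6-iodohexyl)-7-methyl-1,6-dioxaspiro[4.4]nonane F10. Iodine–zinc exchange with Et2Zn (CuI cat., neat, 50 °C, volatiles then removed in vacuo) gives dialkylzinc 12, which is taken on with (Me3SiCH2)2Zn as in step 5.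

Further compounds
F1 | step 6 | (1R)-1-(2-bromo-3,5-dimethoxyphenyl)-7-[(2S,5R,7S)-7-methyl-1,6-dioxaspiro[4.4]nonan-2-yl]heptan-1-ol | COc1cc(OC)c(Br)c(c1)[C@@H](CCCCCC[C@H]1CC[C@@]2(CC[C@H](C)O2)O1)O
F2 | step 4 | (S)-4-hydroxydec-9-enoic acid | C=CCCCC[C@H](O)CCC(=O)O
F3 | step 4 | (S)-5-(hex-5-en-1-yl)oxolan-2-one | C=CCCCC[C@H]1CCC(=O)O1
F4 | step 4 | (S)-5-(hex-5-en-1-yl)-4,5-dihydrofuran-2-yl diphenyl phosphate | C=CCCCC[C@H]1CC=C(OP(=O)(Oc2ccccc2)Oc2ccccc2)O1
F5 | step 4 | (S)-tert-butyl(but-3-en-2-yloxy)dimethylsilane | C[C@H](O[Si](C)(C)C(C)(C)C)C=C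
F6 | step 4 | 9-[(3S)-3-(tert-butyldimethylsilyloxy)butyl]-9-borabicyclo[3.3.1]nonane | C[C@H](O[Si](C)(C)C(C)(C)C)CCB1C2CCCC1CCC2
F7 | step 4 | tert-butyl{[(2S)-4-[(5S)-5-(hex-5-en-1-yl)-4,5-dihydrofuran-2-yl]butan-2-yl]oxy}dimethylsilane | C=CCCCC[C@H]1CC=C(CC[C@H](C)O[Si](C)(C)C(C)(C)C)O1
F8 | step 4 | (2S)-4-[(5S)-5-(hex-5-en-1-yl)-4,5-dihydrofuran-2-yl]butan-2-ol | C=CCCCC[C@H]1CC=C(CC[C@H](C)O)O1
F9 | step 5 | chlorobis(cyclopentadienyl){6-[(2S,5R,7S)-7-methyl-1,6-dioxaspiro[4.4]nonan-2-yl]hexyl}zirconium (cyclopentadienyl rings drawn σ-bound) | Cl[Zr](CCCCCC[C@H]1CC[C@@]2(CC[C@H](C)O2)O1)(C1C=CC=C1)C1C=CC=C1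
F10 | step 5 | (2S,5R,7S)-2-(6-iodohexyl)-7-methyl-1,6-dioxaspiro[4.4]nonane | ICCCCCC[C@H]1CC[C@@]2(CC[C@H](C)O2)O1
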